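The runs are calculated from invented constants, and the scatter is random.

Read concentrations, not percentages.

| setting | Sunday's | Friday's | flask |
|---|---|---|---|
| solid substrate | 0.14 M | 0.22 M | 0.10 M |
| remark | run made earlier | run made earlier |  |
| time |  |  | 1.0 h |

- Sunday's (time / min: target / %, self-condensation product / %): 4.00: 1.7, 1.6; 6.00: 4.5, 1.5; 10.0: 4.3, 3.4; 20.0: 9.4, 13.0; 30.0: 11.6, 23.0; 50.0: 7.7, 49.5
- Friday's (time / min: target / %, self-condensation product / %): 8.00: 2.7, 2.1; 15.0: 4.9, 6.0; 25.0: 5.2, 12.5; 30.0: 6.0, 14.9; 40.0: 6.5, 22.6; 50.0: 9.1, 33.7

(each reading ± 1 percentage point)

- how much target the flask holds at 1.0 h, in percent of the solid substrate charged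
- how much self-condensation product the flask holds at 1.0 h, in percent of the solid substrate charged
- how much starting material the flask holds at 1.0 h, in percent of the solid substrate charged

- percent here means solid substrate units held: one self-condensation product counts as two
- solid substrate is a solid; its amount is given per volume of the solution
- at the start none of the solid substrate is in solution
- starting material means what is dissolved; the solid is not counted in it

Between 30.0 min and 50.0 min the self-condensation product gains 0.00186 M/min in Sunday's run and 0.00207 M/min in Friday's, counted in solid substrate units, and the two rates lie close although the charges are 0.14 M and 0.22 M. Across those readings c(target) averages 0.0151 M. Taking target as a gauge of what is dissolved gives 8.65 /M/min for κ, the condensation constant referred to target: self-condensation rate over c(target) squared.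

Sunday's target drops between those readings, so its solid seems gone near 40.0 min. That reads as dissolving at 0.00350 M/min, and the flask's charge then lasts 28.6 min. About 0.0322 M should have condensed by then, leaving a dissolved pool S of 0.0678 M. With target a fixed share φ of S, the pool then falls at κφ² times S squared, a second-order decay with no feed. Plateau target over that pool gives φ = 0.222 and self-condensation product 64.5 % at 1.0 h.

φ is the weak link. Sunday's last reading, taken as lying after its solid is gone, gives it as target over what has not condensed: 0.152. This reckoning therefore commits to S = 0.0475 M: target 7.24 %, self-condensation product 52.5 %, and, counting the rest of the pool as starting material, 40.2 %, the softest figure.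

The forecast says 13 % target, 74 % self-condensation product and 13 % starting material, holding that “dissolved material climbs toward saturation and condenses at second order”. It stands above this reckoning in self-condensation product and below it in starting material.

The flask gives 7.64 % target, 54.6 % self-condensation product and 8.91 % starting material, beside 24.9 % isomer of the product and 3.99 % third isomer, both of which the reckoning's 40.2 % had counted as starting material.

    starting material ⇌ target (K = 0.840, k = 0.440 /min)
    starting material ⇌ third isomer (K = 0.430, k = 0.120 /min)
    2 starting material → self-condensation product (k = 3.20 /M/min)
    starting material ⇌ isomer of the product (K = 2.50, k = 0.280 /min)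
    solid substrate ⇌ starting material, rate k5*(cs5 - [starting material]) while solid is left; crystals form when [starting material] > cs5 (solubility = 35.0 mM, k = 0.160 /min)

The flask's solid substrate stands at 0 % at 0.500 h. For second-order decay the time-mean of c squared is the product of the end values, so κ and this flask's c(target) from 0.500 h to 1.0 h give a gain of 24.8 % of the charge; the flask's self-condensation product gains 23 percentage points.

For the neighbour charged with 0.040 M, taking everything as dissolved from the start and φ = 0.168 from this flask, κ gives S = 0.0252 M, so 37.0 % self-condensation product and 10.6 % target. That neighbour holds 39.8 % self-condensation product and 10.4 % target at 1.0 h.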